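**Retrosynthetic overview**
- The target comes from its 7,5'-di-O-benzyl ether by hydrogenolysis; the four methyl ethers are carried through unchanged.
- Ring C (the pyranone) is the only ring made, and it is made last, by I2/DMSO oxidative cyclisation of a 2'-hydroxychalcone.
- The chalcone comes from the key C–C bond formation: an intermolecular Claisen–Schmidt aldol condensation of a ring A methyl ketone with a ring B aldehyde.
- Ring A ketone (4-benzyloxy-6-hydroxy-2,3-dimethoxyacetophenone) comes from phloroacetophenone: dibenzylation, O-methylation, chelation-controlled ortho-debenzylation, Elbs para-hydroxylation, selective O-methylation.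
- Ring B aldehyde (3-benzyloxy-4,5-dimethoxybenzaldehyde) comes from 5-bromovanillin: Br to OH, selective 4-O-methylation, benzylation.

Assumption: the target has no stereocentre and no stereogenic double bond, so it is one achiral compound and no enantiocontrol is needed.

**Route**

Step 1
Reactants: 1 2',4',6'-trihydroxyacetophenone (phloroacetophenone)
Product: 2 1-[2,4-bis(benzyloxy)-6-hydroxyphenyl]ethanone
Conditions: BnBr (2.1 equiv), K2CO3 (2.5 equiv), DMF, rt, 18 h
Reagents that add atoms: benzyl bromide, BrCc1ccccc1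
Why: Williamson O-benzylation alkylates the para-OH and one ortho-OH, while the last ortho-OH stays free because it is locked in a hydrogen bond to the ketone.

Step 2
Reactants: 2 1-[2,4-bis(benzyloxy)-6-hydroxyphenyl]ethanone
Product: 3 1-[2,4-bis(benzyloxy)-6-methoxyphenyl]ethanone
Conditions: MeI (3 equiv), K2CO3 (3 equiv), DMF, 60 °C, 12 h
Reagents that add atoms: iodomethane, CI
Why: Williamson O-methylation under forcing conditions (excess MeI, warm DMF), which the hydrogen-bonded ortho-phenol needs; benzyl ethers and ketone are inert.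

Step 3
Reactants: 3 1-[2,4-bis(benzyloxy)-6-methoxyphenyl]ethanone
Product: 4 1-[4-(benzyloxy)-2-hydroxy-6-methoxyphenyl]ethanone
Conditions: MgBr2·OEt2 (3 equiv), toluene/Et2O, 80 °C, 24 h; then 1 M HCl
Reagents that add atoms: none
Why: Chelation-controlled Lewis-acid ether cleavage: Mg held between the ketone oxygen and the ortho benzyloxy oxygen lets bromide remove only that benzyl group by SN2, the unchelated 4-OBn is untouched and the ortho methyl ether is a much poorer SN2 partner.

Step 4
Reactants: 4 1-[4-(benzyloxy)-2-hydroxy-6-methoxyphenyl]ethanone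
Product: 6 1-[4-(benzyloxy)-3,6-dihydroxy-2-methoxyphenyl]ethanone, via potassium aryl sulfate 5 (not isolated)
Conditions: K2S2O8 (1.1 equiv), 10% aq NaOH/pyridine, 15–20 °C, 24 h; acidify to pH 4, extract unreacted 4 (recycled); then 2 M HCl, Na2SO3, 85 °C, 30 min
Reagents that add atoms: potassium peroxodisulfate, [K+].[K+].[O-]S(=O)(=O)OOS(=O)(=O)[O-]
Why: Elbs persulfate oxidation: the phenoxide attacks peroxodisulfate through the carbon para to the phenoxide oxygen (the free site between the two alkoxy groups), and warm acid hydrolyses the aryl sulfate to the hydroquinone.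

Step 5
Reactants: 6 1-[4-(benzyloxy)-3,6-dihydroxy-2-methoxyphenyl]ethanone
Product: 7 1-[4-(benzyloxy)-6-hydroxy-2,3-dimethoxyphenyl]ethanone
Conditions: MeI (1.1 equiv), K2CO3 (1.2 equiv), acetone, reflux, 6 h
Reagents that add atoms: iodomethane, CI
Why: Selective Williamson O-methylation: the new 3-OH is a free phenol, whereas the 6-OH is chelated to the ketone and is not alkylated by one equivalent of MeI in acetone (compare the forcing conditions of step 2).

Step 6
Reactants: 8 5-bromovanillin (3-bromo-4-hydroxy-5-methoxybenzaldehyde)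
Product: 9 3,4-dihydroxy-5-methoxybenzaldehyde (5-hydroxyvanillin)
Conditions: NaOH (8% aq, 7 equiv), Cu powder (5 mol%), reflux, N2, 24 h; then HCl to pH 2
Reagents that add atoms: sodium hydroxide, [Na+].[OH-]
Why: Copper-mediated Ullmann-type hydroxylation of the aryl bromide, the classical preparation of 5-hydroxyvanillin; the aldehyde is protected from Cannizzaro reaction because it is conjugated to the para-phenoxide.

Step 7
Reactants: 9 3,4-dihydroxy-5-methoxybenzaldehyde
Product: 10 3-hydroxy-4,5-dimethoxybenzaldehyde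
Conditions: Me2SO4 (1.05 equiv), Na2CO3 (1.1 equiv), acetone, reflux, 5 h
Reagents that add atoms: dimethyl sulfate, COS(=O)(=O)OC
Why: Regioselective Williamson O-methylation: the 4-OH para to the formyl group is about two pKa units more acidic than the 3-OH, so the weak base ionises and methylates only it.

Step 8
Reactants: 10 3-hydroxy-4,5-dimethoxybenzaldehyde
Product: 11 3-(benzyloxy)-4,5-dimethoxybenzaldehyde
Conditions: BnBr (1.2 equiv), K2CO3 (1.5 equiv), DMF, rt, 6 h
Reagents that add atoms: benzyl bromide, BrCc1ccccc1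
Why: Williamson O-benzylation of the one remaining phenol; the non-enolisable aldehyde is inert to K2CO3.

Step 9
Reactants: 7 1-[4-(benzyloxy)-6-hydroxy-2,3-dimethoxyphenyl]ethanone; 11 3-(benzyloxy)-4,5-dimethoxybenzaldehyde
Product: 13 (2E)-1-[4-(benzyloxy)-6-hydroxy-2,3-dimethoxyphenyl]-3-[3-(benzyloxy)-4,5-dimethoxyphenyl]prop-2-en-1-one, via β-hydroxy ketone 12 (not isolated)
Conditions: KOH (50% aq, 10 equiv), EtOH, rt, 48 h; then 1 M HCl, 0 °C
Reagents that add atoms: none
Why: Claisen–Schmidt condensation (crossed intermolecular aldol, then E1cB dehydration): the methyl ketone is the only enolisable partner and the aldehyde the only good electrophile, so one racemic β-hydroxy ketone forms and loses water, erasing its stereocentre, to give the thermodynamically favoured (E)-enone.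

Step 10
Reactants: 13 (2E)-1-[4-(benzyloxy)-6-hydroxy-2,3-dimethoxyphenyl]-3-[3-(benzyloxy)-4,5-dimethoxyphenyl]prop-2-en-1-one
Product: 16 7-(benzyloxy)-2-[3-(benzyloxy)-4,5-dimethoxyphenyl]-5,6-dimethoxy-4H-chromen-4-one, via flavanone 14 (not isolated), via trans-3-iodoflavanone 15 (not isolated)
Conditions: I2 (10 mol%), DMSO, 120 °C, 3 h; then aq Na2S2O3
Reagents that add atoms: none
Why: Iodine/DMSO oxidative cyclisation: intramolecular oxa-Michael addition of the 2'-OH closes ring C to the racemic flavanone, α-iodination and loss of HI give the flavone, and DMSO reoxidises HI to I2, so both transient stereocentres vanish.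

Step 11
Reactants: 16 7-(benzyloxy)-2-[3-(benzyloxy)-4,5-dimethoxyphenyl]-5,6-dimethoxy-4H-chromen-4-one
Product: 17 7-hydroxy-2-(3-hydroxy-4,5-dimethoxyphenyl)-5,6-dimethoxy-4H-chromen-4-one (7,5'-dihydroxy-5,6,3',4'-tetramethoxyflavone)
Conditions: H2 (1 atm), 10% Pd/C, THF/MeOH 1:1, rt, 3 h (stopped at full debenzylation)
Reagents that add atoms: none
Why: Catalytic hydrogenolysis cleaves both benzyl aryl ethers; aryl methyl ethers are inert and the C2=C3 bond of the pyranone is not reduced under these mild conditions.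

**Compound list**
1 | 2',4',6'-trihydroxyacetophenone (phloroacetophenone) | CC(=O)c1c(O)cc(O)cc1O | starting material
2 | 1-[2,4-bis(benzyloxy)-6-hydroxyphenyl]ethanone | CC(=O)c1c(O)cc(OCc2ccccc2)cc1OCc1ccccc1 | intermediate
3 | 1-[2,4-bis(benzyloxy)-6-methoxyphenyl]ethanone | CC(=O)c1c(OC)cc(OCc2ccccc2)cc1OCc1ccccc1 | intermediate
4 | 1-[4-(benzyloxy)-2-hydroxy-6-methoxyphenyl]ethanone | CC(=O)c1c(O)cc(OCc2ccccc2)cc1OC | intermediate
5 | potassium 3-acetyl-6-(benzyloxy)-4-hydroxy-2-methoxyphenyl sulfate (formed in the flask, not isolated) | CC(=O)c1c(O)cc(OCc2ccccc2)c(OS(=O)(=O)[O-])c1OC.[K+] | intermediate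
6 | 1-[4-(benzyloxy)-3,6-dihydroxy-2-methoxyphenyl]ethanone | CC(=O)c1c(O)cc(OCc2ccccc2)c(O)c1OC | intermediate
7 | 1-[4-(benzyloxy)-6-hydroxy-2,3-dimethoxyphenyl]ethanone | CC(=O)c1c(O)cc(OCc2ccccc2)c(OC)c1OC | intermediate
8 | 5-bromovanillin (3-bromo-4-hydroxy-5-methoxybenzaldehyde) | COc1cc(C=O)cc(Br)c1O | starting material
9 | 3,4-dihydroxy-5-methoxybenzaldehyde (5-hydroxyvanillin) | COc1cc(C=O)cc(O)c1O | intermediate
10 | 3-hydroxy-4,5-dimethoxybenzaldehyde | COc1cc(C=O)cc(O)c1OC | intermediate
11 | 3-(benzyloxy)-4,5-dimethoxybenzaldehyde | COc1cc(C=O)cc(OCc2ccccc2)c1OC | intermediate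
12 | 1-[4-(benzyloxy)-6-hydroxy-2,3-dimethoxyphenyl]-3-[3-(benzyloxy)-4,5-dimethoxyphenyl]-3-hydroxypropan-1-one (racemic, not isolated) | COc1cc(C(O)CC(=O)c2c(O)cc(OCc3ccccc3)c(OC)c2OC)cc(OCc2ccccc2)c1OC | intermediate
13 | (2E)-1-[4-(benzyloxy)-6-hydroxy-2,3-dimethoxyphenyl]-3-[3-(benzyloxy)-4,5-dimethoxyphenyl]prop-2-en-1-one | COc1cc(/C=C/C(=O)c2c(O)cc(OCc3ccccc3)c(OC)c2OC)cc(OCc2ccccc2)c1OC | intermediate
14 | 7-(benzyloxy)-2-[3-(benzyloxy)-4,5-dimethoxyphenyl]-5,6-dimethoxy-2,3-dihydro-4H-chromen-4-one (racemic flavanone, not isolated) | COc1cc(C2CC(=O)c3c(OC)c(OC)c(OCc4ccccc4)cc3O2)cc(OCc2ccccc2)c1OC | intermediate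
15 | trans-7-(benzyloxy)-2-[3-(benzyloxy)-4,5-dimethoxyphenyl]-3-iodo-5,6-dimethoxy-2,3-dihydro-4H-chromen-4-one (racemic, one enantiomer drawn, not isolated) | COc1cc([C@H]2Oc3cc(OCc4ccccc4)c(OC)c(OC)c3C(=O)[C@@H]2I)cc(OCc2ccccc2)c1OC | intermediate
16 | 7-(benzyloxy)-2-[3-(benzyloxy)-4,5-dimethoxyphenyl]-5,6-dimethoxy-4H-chromen-4-one | COc1cc(-c2cc(=O)c3c(OC)c(OC)c(OCc4ccccc4)cc3o2)cc(OCc2ccccc2)c1OC | intermediate
17 | 7-hydroxy-2-(3-hydroxy-4,5-dimethoxyphenyl)-5,6-dimethoxy-4H-chromen-4-one (achiral) | COc1cc(-c2cc(=O)c3c(OC)c(OC)c(O)cc3o2)cc(O)c1OC | target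

**Summary**
Total step count: 11.
Longest linear sequence: 8 steps (steps 1, 2, 3, 4, 5, 9, 10, 11, from 1 to 17); the ring B branch (steps 6, 7, 8) joins at step 9.

Three steps most likely to fail, each with a fallback:

1. Step 4 (Elbs oxidation: conversion is usually low and the aryl sulfate can be lost in the work-up). The fallback sets out from 4. It oxidises 4 with (KSO3)2NO (Fremy's salt, 2.2 equiv) in acetone/aqueous KH2PO4 at rt (Teuber oxidation) to the para-quinone 2-acetyl-5-(benzyloxy)-3-methoxycyclohexa-2,5-diene-1,4-dione F1. The crude quinone is then shaken in EtOAc with aqueous Na2S2O4, which reduces it to the hydroquinone 6, where the route resumes.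

2. Step 7 (mono-methylation of a catechol: over-methylation or the wrong regioisomer). The fallback sets out from 8. The single phenol is methylated (MeI, K2CO3, DMF) to 3-bromo-4,5-dimethoxybenzaldehyde F2. Miyaura borylation (B2pin2, PdCl2(dppf) 3 mol%, KOAc, dioxane, 90 °C) converts the bromide into 3,4-dimethoxy-5-(4,4,5,5-tetramethyl-1,3,2-dioxaborolan-2-yl)benzaldehyde F3. Oxidation of the C–B bond with NaBO3·4H2O in THF/H2O at rt gives the phenol 10. This replaces steps 6 and 7, and the position of the free hydroxyl is fixed by the bromine of 8.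

3. Step 3 (removal of one of two benzyl ethers: partial loss of the 4-OBn or of the methyl ether is possible). The fallback sets out from 3. Both benzyl groups are removed by hydrogenolysis (H2, 10% Pd/C, EtOAc/MeOH, rt) to give 1-(2,4-dihydroxy-6-methoxyphenyl)ethanone F4. Only the unchelated 4-OH is then benzylated (BnBr 1.05 equiv, K2CO3, acetone, reflux), which arrives at 4.

**Further compounds**
F1 | step 4 | 2-acetyl-5-(benzyloxy)-3-methoxycyclohexa-2,5-diene-1,4-dione | CC(=O)C1=C(OC)C(=O)C(OCc2ccccc2)=CC1=O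
F2 | step 7 | 3-bromo-4,5-dimethoxybenzaldehyde | COc1cc(C=O)cc(Br)c1OC
F3 | step 7 | 3,4-dimethoxy-5-(4,4,5,5-tetramethyl-1,3,2-dioxaborolan-2-yl)benzaldehyde | COc1cc(C=O)cc(B2OC(C)(C)C(C)(C)O2)c1OC
F4 | step 3 | 1-(2,4-dihydroxy-6-methoxyphenyl)ethanone | CC(=O)c1c(O)cc(O)cc1OC
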